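**Strategy**

Ring A of the flavone (C4a–C5–C6–C7–C8–C8a) carries para oxygens at C5 and C8 around vicinal methoxyls at C6 and C7, which is the oxygenation pattern of a squarate ester. It is therefore cut at C4a–C5 and C8–C8a: C5–C8 come from dimethyl squarate, rings C and B from a preformed 2-anisyl-3-methoxy-4-pyranone. The precursor is the 4-hydroxycyclobutenone obtained by adding the 5-metallated pyranone to squarate. On heating it opens to a dienylketene that closes onto the free pyranone CH and aromatises, so one operation makes ring A with all four oxygens in place; the chelated 5-OH then allows methylation of O8 alone.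

Key step: step 5

Remark on stereochemistry: the target has no stereocentre or other stereogenic element, so it is a single achiral compound. The stereocentres that occur on the way (in 5, 10 and 12) are formed as racemates and disappear again.

Remark on numbering: in 10 the pyranone is named as a substituent, so its free CH is pyranyl C2. The same atom is C6 in the parent pyranones 6 and 7, and it becomes chromone C8a.

**Route**

Step 1
Reactants: 1 4-methoxyphenylmagnesium bromide; 2 N,2-dimethoxy-N-methylacetamide
Product: 3 2-methoxy-1-(4-methoxyphenyl)ethan-1-one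
Conditions: THF, 0 °C to rt; 1 M HCl
Reagents that add atoms: none
Why: Weinreb ketone synthesis, in which the magnesium chelate of the tetrahedral adduct survives until acidic work-up so that the Grignard reagent adds only once; this avoids a Friedel–Crafts acylation with an alkoxyacetyl chloride, which tends to lose CO under Lewis acids.

Step 2
Reactants: 3 2-methoxy-1-(4-methoxyphenyl)ethan-1-one; 4 (E)-3-ethoxyacryloyl chloride
Product: 6 3-methoxy-2-(4-methoxyphenyl)-4H-pyran-4-one, via ethoxyvinyl β-diketone 5 (not isolated)
Conditions: 3 (2 equiv), LiHMDS (2 equiv), toluene–THF, 0 °C; then 4 (1 equiv); NH4Cl work-up; crude 5, TFA, CH2Cl2, rt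
Reagents that add atoms: none
Why: C-acylation of a lithium ketone enolate by an acid chloride (Claisen-type acylation, the second equivalent of enolate deprotonating 5) should give the β-diketone, whose enol oxygen then adds to the β-ethoxyenone and expels ethanol under acid, the usual cyclodehydration of 1,3,5-tricarbonyl equivalents to 4-pyranones; the substitution pattern is fixed by the connectivity of 3 and 4.

Step 3
Reactants: 6 3-methoxy-2-(4-methoxyphenyl)-4H-pyran-4-one
Product: 7 5-iodo-3-methoxy-2-(4-methoxyphenyl)-4H-pyran-4-one
Conditions: NIS (1.1 equiv), TFA (cat.), MeCN, 0 °C to rt, dark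
Reagents that add atoms: N-iodosuccinimide, O=C1CCC(=O)N1I
Why: Electrophilic iodination of a vinylogous ester: C5 is the β-carbon of the O1–C6=C5 enol ether and the only nucleophilic ring position left (C3 is substituted, C6 is electrophilic), while the anisyl ring is deactivated by conjugation with the pyranone.

Step 4
Reactants: 7 5-iodo-3-methoxy-2-(4-methoxyphenyl)-4H-pyran-4-one; 8 dimethyl squarate
Product: 10 rac-4-hydroxy-2,3-dimethoxy-4-[5-methoxy-6-(4-methoxyphenyl)-4-oxo-4H-pyran-3-yl]cyclobut-2-en-1-one, via pyranonylmagnesium chloride 9 (not isolated)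
Conditions: i-PrMgCl·LiCl (1.05 equiv), THF, −40 °C; then cannulated into 8 (1.3 equiv), THF, −78 °C; sat. NH4Cl at −78 °C
Reagents that add atoms: none
Why: Iodine–magnesium exchange with the turbo-Grignard reagent should give a carbonyl-chelated alkenylmagnesium species at low temperature, and its 1,2-addition to one carbonyl of a squarate ester is the standard entry to 4-substituted 4-hydroxycyclobutenones (this forms C4a–C5); the carbinol stereocentre arises without control, as a racemate, and is erased in step 5.

Step 5
Reactants: 10 rac-4-hydroxy-2,3-dimethoxy-4-[5-methoxy-6-(4-methoxyphenyl)-4-oxo-4H-pyran-3-yl]cyclobut-2-en-1-one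
Product: 13 5,8-dihydroxy-3,6,7-trimethoxy-2-(4-methoxyphenyl)-4H-chromen-4-one, via dienylketene 11 (not isolated), via bicyclic dienone 12 (not isolated)
Conditions: degassed toluene, 110 °C, Ar, high dilution (p-xylene, 138 °C if slow)
Reagents that add atoms: none
Why: Thermal conrotatory 4π ring opening of the cyclobutenone should give the (Z)-dienylketene 11, which undergoes 6π-electrocyclisation between the ketene carbon and the pyranyl C2–H carbon (future C8a) to give dienone 12, and enolisation of 12 aromatises ring A to the hydroquinone 13. The closest known reaction is the Moore-type ring expansion of 4-alkenyl- and 4-(hetero)aryl-4-hydroxycyclobutenones derived from squarate esters, the pyranonyl group behaving as a 2-alkoxyvinyl substituent. The one ring closed is the six-membered carbocycle A, formed by a thermally allowed disrotatory 6π-electrocyclisation with C8–C8a as the new bond. No stereocentre survives: the carbinol carbon of 10 becomes sp2 C5 and C8a of 12 is planarised on aromatisation. The step needs torquoselectivity, supplied by the hydroxyl donor, which rotates outward and so turns the pyranyl group inward toward the ketene; it also needs regioselective closure, secured because only one neighbour of the attachment carbon is a CH, the other being the C4 carbonyl carbon. Exclusion of air should keep the electron-rich hydroquinone from oxidising to the 5,8-quinone, which a wash with aqueous dithionite would return to 13.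

Step 6
Reactants: 13 5,8-dihydroxy-3,6,7-trimethoxy-2-(4-methoxyphenyl)-4H-chromen-4-one
Product: 14 5-hydroxyauranetin (5-hydroxy-3,6,7,8-tetramethoxy-2-(4-methoxyphenyl)-4H-chromen-4-one)
Conditions: MeI (1.1 equiv), K2CO3 (1.1 equiv), degassed acetone, rt, Ar
Reagents that add atoms: iodomethane, CI
Why: Williamson O-methylation under chelation control: the 5-OH is held in a hydrogen bond to the C4 carbonyl and is much less acidic and nucleophilic than the free 8-OH, the classical basis for partial methylation of 5,8-dihydroxyflavones.

**Compound list**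

1 | 4-methoxyphenylmagnesium bromide | COc1ccc([Mg]Br)cc1 | starting material
2 | N,2-dimethoxy-N-methylacetamide | COCC(=O)N(C)OC | starting material
3 | 2-methoxy-1-(4-methoxyphenyl)ethan-1-one | COCC(=O)c1ccc(OC)cc1 | intermediate
4 | (E)-3-ethoxyacryloyl chloride | CCO/C=C/C(=O)Cl | starting material
5 | (E)-5-ethoxy-2-methoxy-1-(4-methoxyphenyl)pent-4-ene-1,3-dione (racemic at C2) | CCO/C=C/C(=O)C(OC)C(=O)c1ccc(OC)cc1 | intermediate
6 | 3-methoxy-2-(4-methoxyphenyl)-4H-pyran-4-one | COc1ccc(-c2occc(=O)c2OC)cc1 | intermediate
7 | 5-iodo-3-methoxy-2-(4-methoxyphenyl)-4H-pyran-4-one | COc1ccc(-c2occ(I)c(=O)c2OC)cc1 | intermediate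
8 | dimethyl squarate (3,4-dimethoxycyclobut-3-ene-1,2-dione) | COC1=C(OC)C(=O)C1=O | starting material
9 | [5-methoxy-6-(4-methoxyphenyl)-4-oxo-4H-pyran-3-yl]magnesium chloride (LiCl complex) | COc1ccc(-c2occ([Mg]Cl)c(=O)c2OC)cc1 | intermediate
10 | 4-hydroxy-2,3-dimethoxy-4-[5-methoxy-6-(4-methoxyphenyl)-4-oxo-4H-pyran-3-yl]cyclobut-2-en-1-one (racemic, one stereocentre at C4) | COC1=C(OC)C(O)(c2coc(-c3ccc(OC)cc3)c(OC)c2=O)C1=O | intermediate
11 | (3Z)-4-hydroxy-2,3-dimethoxy-4-[5-methoxy-6-(4-methoxyphenyl)-4-oxo-4H-pyran-3-yl]buta-1,3-dien-1-one (hydroxyl trans, pyranyl cis to the ketene carbon) | O=C=C(OC)/C(OC)=C(/O)c1coc(-c2ccc(OC)cc2)c(OC)c1=O | intermediate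
12 | 5-hydroxy-3,6,7-trimethoxy-2-(4-methoxyphenyl)-8aH-chromene-4,8-dione (racemic at C8a) | COc1ccc(C2=C(OC)C(=O)C3=C(O)C(OC)=C(OC)C(=O)C3O2)cc1 | intermediate
13 | 5,8-dihydroxy-3,6,7-trimethoxy-2-(4-methoxyphenyl)-4H-chromen-4-one | COc1ccc(-c2oc3c(O)c(OC)c(OC)c(O)c3c(=O)c2OC)cc1 | intermediate
14 | 5-hydroxyauranetin, 5-hydroxy-3,6,7,8-tetramethoxy-2-(4-methoxyphenyl)-4H-chromen-4-one (achiral) | COc1ccc(-c2oc3c(OC)c(OC)c(OC)c(O)c3c(=O)c2OC)cc1 | target

**Step count**

Total steps: 6. Longest linear sequence: 6 steps (1 and 2 to 14; 4 and 8 enter as purchased).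

**Steps most likely to fail**

Step 5. The dienylketene may be diverted before it closes onto the pyranyl CH: the neighbouring hydroxyl can capture the ketene (lactone formation), or the free hydroquinone can be lost by oxidation at the temperature needed. The fallback sets out from 10 and changes the substrate to the O-protected series, for which ring expansion to mono-protected hydroquinones is established. TBSOTf and 2,6-lutidine in CH2Cl2 at −78 °C should give 4-[(tert-butyldimethylsilyl)oxy]-2,3-dimethoxy-4-[5-methoxy-6-(4-methoxyphenyl)-4-oxo-4H-pyran-3-yl]cyclobut-2-en-1-one F1. Heating F1 in toluene or xylene should give 5-[(tert-butyldimethylsilyl)oxy]-8-hydroxy-3,6,7-trimethoxy-2-(4-methoxyphenyl)-4H-chromen-4-one F2, in which the oxygen can no longer trap the ketene, no quinone can form and only O8 is free. Methylation with MeI and K2CO3 in acetone should give 5-[(tert-butyldimethylsilyl)oxy]-3,6,7,8-tetramethoxy-2-(4-methoxyphenyl)-4H-chromen-4-one F3, and TBAF buffered with AcOH in THF should release the 5-OH. The detour bypasses 13 and comes back to the route at 14.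

Step 4. The magnesiated pyranone may fragment by β-elimination of the ring oxygen (ring opening to an ynone), or the isopropyl reagent may add to the pyranone before exchange is complete. The fallback sets out from 7 and makes the carbon–metal bond by oxidative insertion instead of exchange. Zinc dust and LiCl in THF at 25 °C should give [5-methoxy-6-(4-methoxyphenyl)-4-oxo-4H-pyran-3-yl]zinc iodide F4, an organozinc too weakly basic to eliminate and compatible with the enone. Its addition to the strained, electrophilic carbonyl of 8 would be driven by MgCl2 (Lewis-acid-accelerated carbonyl addition of organozinc halides). The detour comes back to the route at 10.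

Step 3. Iodination of 6 may be sluggish or may spill over onto the anisyl ring ortho to its methoxyl. The fallback sets out from 3 and places the iodine while the ring is being closed, so that its position is fixed by mechanism. Claisen condensation of 3 with ethyl acetate and NaH should give 2-methoxy-1-(4-methoxyphenyl)butane-1,3-dione F5. DMF dimethyl acetal should condense at its only methyl group to give (E)-5-(dimethylamino)-2-methoxy-1-(4-methoxyphenyl)pent-4-ene-1,3-dione F6. Iodine in CHCl3 should then iodinate the enaminone α-carbon, after which the enol oxygen closes onto the iminium carbon with loss of dimethylamine, the way 3-iodochromones are made from 2-hydroxyaryl enaminones. The detour also bypasses step 2 and comes back to the route at 7.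

**Further compounds**

F1 | step 5 | 4-[(tert-butyldimethylsilyl)oxy]-2,3-dimethoxy-4-[5-methoxy-6-(4-methoxyphenyl)-4-oxo-4H-pyran-3-yl]cyclobut-2-en-1-one (racemic) | COC1=C(OC)C(O[Si](C)(C)C(C)(C)C)(c2coc(-c3ccc(OC)cc3)c(OC)c2=O)C1=O
F2 | step 5 | 5-[(tert-butyldimethylsilyl)oxy]-8-hydroxy-3,6,7-trimethoxy-2-(4-methoxyphenyl)-4H-chromen-4-one | COc1ccc(-c2oc3c(O)c(OC)c(OC)c(O[Si](C)(C)C(C)(C)C)c3c(=O)c2OC)cc1
F3 | step 5 | 5-[(tert-butyldimethylsilyl)oxy]-3,6,7,8-tetramethoxy-2-(4-methoxyphenyl)-4H-chromen-4-one | COc1ccc(-c2oc3c(OC)c(OC)c(OC)c(O[Si](C)(C)C(C)(C)C)c3c(=O)c2OC)cc1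
F4 | step 4 | [5-methoxy-6-(4-methoxyphenyl)-4-oxo-4H-pyran-3-yl]zinc iodide | COc1ccc(-c2occ([Zn]I)c(=O)c2OC)cc1
F5 | step 3 | 2-methoxy-1-(4-methoxyphenyl)butane-1,3-dione (racemic) | COC(C(C)=O)C(=O)c1ccc(OC)cc1
F6 | step 3 | (E)-5-(dimethylamino)-2-methoxy-1-(4-methoxyphenyl)pent-4-ene-1,3-dione (racemic) | COC(C(=O)/C=C/N(C)C)C(=O)c1ccc(OC)cc1
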